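**Strategy.** Everything rests on disconnecting the indole N1–C7a bond. A 2,2-diaryl nitroethene, holding a 5-bromo-2-methoxyphenyl group and the masked aminopyrimidine on one alkene carbon, is deoxygenated to a vinyl nitrene/2H-azirine, which closes the pyrrole ring in a single operation. The step exploits the benzene ring of the indole: of the two carbons ortho to C3a, C4 bears oxygen, so the nitrogen attached to C2 has only the C–H at C7a to attack, and C7–Br and C4–O are already in place in the aryl group. In the precursor the C4' amine is a bis(4-methoxybenzyl)amine, C2' carries chlorine and the phenol is a methyl ether.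

Key step: step 4

Locants: indole N1, C2, C3, C3a, C4–C7, C7a; pyrimidine atoms are primed (C2' halogen, C4' amine, C5' joined to C3). PMB = 4-methoxybenzyl.
Assumption: step 3 may give both alkene isomers of 8; both lead to the same azirine, and 8 is drawn as the E isomer.

**Step 1**
Reactants: 1 1-(2,4-dichloropyrimidin-5-yl)ethan-1-one; 2 bis(4-methoxybenzyl)amine
Product: 3 1-{4-[bis(4-methoxybenzyl)amino]-2-chloropyrimidin-5-yl}ethan-1-one
Conditions: K2CO3, MeCN, 0 °C to rt
Reagents that add atoms: none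
Why: Nucleophilic aromatic substitution (SNAr): C4' of the 2,4-dichloropyrimidine is the more electrophilic carbon and is further activated by the ortho acetyl group, so the secondary amine should displace that chloride and leave C2'–Cl in place.

**Step 2**
Reactants: 4 2,4-dibromo-1-methoxybenzene; 3 1-{4-[bis(4-methoxybenzyl)amino]-2-chloropyrimidin-5-yl}ethan-1-one
Product: 7 5-[1-(5-bromo-2-methoxyphenyl)ethenyl]-2-chloro-N,N-bis(4-methoxybenzyl)pyrimidin-4-amine, via aryl Grignard reagent 5 (not isolated), via tertiary carbinol 6 (not isolated)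
Conditions: 4, iPrMgCl (0.95 equiv), THF, 0 °C to rt; add to 3, LaCl3·2LiCl, THF, 0 °C to rt; then TsOH·H2O (excess), PhMe, 60 °C, same flask
Reagents that add atoms: none
Why: Bromine–magnesium exchange should occur at the bromide ortho to the coordinating methoxy group, the aryl Grignard reagent then adds to the methyl ketone (Grignard 1,2-addition, with LaCl3·2LiCl to suppress enolisation), and the doubly benzylic tertiary alcohol loses water by acid-catalysed E1 dehydration, which also erases the carbinol stereocentre.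

**Step 3**
Reactants: 7 5-[1-(5-bromo-2-methoxyphenyl)ethenyl]-2-chloro-N,N-bis(4-methoxybenzyl)pyrimidin-4-amine
Product: 8 5-[(E)-1-(5-bromo-2-methoxyphenyl)-2-nitroethenyl]-2-chloro-N,N-bis(4-methoxybenzyl)pyrimidin-4-amine
Conditions: AgNO2 (3 equiv), TEMPO (0.4 equiv), 4 Å MS, ClCH2CH2Cl, 70 °C
Reagents that add atoms: AgNO2 (silver nitrite), [Ag+].[O-]N=O
Why: Radical nitration of an alkene (nitro-dehydrogenation): NO2 released from AgNO2 adds to the terminal CH2 to give the diaryl-stabilised radical and TEMPO removes the neighbouring hydrogen, so the nitro group ends on the unsubstituted alkene carbon, and the geometry obtained has no bearing on step 4.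

**Step 4**
Reactants: 8 5-[(E)-1-(5-bromo-2-methoxyphenyl)-2-nitroethenyl]-2-chloro-N,N-bis(4-methoxybenzyl)pyrimidin-4-amine
Product: 11 5-(7-bromo-4-methoxy-1H-indol-3-yl)-2-chloro-N,N-bis(4-methoxybenzyl)pyrimidin-4-amine, via nitrosoalkene 9 (not isolated), via 2H-azirine 10 (not isolated)
Conditions: PPh3 (2.5 equiv), MoO2Cl2(dmf)2 (10 mol%), PhMe, 110 °C
Reagents that add atoms: none
Why: MoO2Cl2(dmf)2 relays oxygen from the nitro group to PPh3 (hexavalent dioxomolybdenum is reduced by the phosphine to a tetravalent oxo species, which takes oxygen from nitrogen), giving nitrosoalkene 9 and then a vinyl nitrene in equilibrium with 2H-azirine 10. The closest known reaction type is the deoxygenative (Cadogan–Sundberg-type) cyclisation of alpha-aryl-beta-nitrostyrenes to 3-arylindoles, which has its counterpart in the thermolysis of 2,2-diarylvinyl azides. The pyrrole ring closes by N1–C7a bond formation in a 1,5-electrocyclisation of the vinyl nitrene onto the C3a=C7a bond of the arene (formally a 5-endo closure), and a hydrogen shift from C7a to N1 restores aromaticity; no stereocentre is created. The step needs ring selectivity between the anisole ring and pyrimidine C6': the electrophilic nitrene should favour the pi-rich anisole ring over the pi-deficient C5'=C6' bond, and the bulky N(PMB)2 group at C4' twists the pyrimidine out of conjugation with the nitrene. Site selectivity on the anisole ring is fixed by the methoxy group, which blocks the second ortho carbon, and chemoselectivity by the fully substituted amine nitrogen, which cannot add to 9 or 10. Either geometrical isomer of 8 is usable, since in 10 the former alkene carbon holds both rings on one sp3 centre.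

**Step 5**
Reactants: 11 5-(7-bromo-4-methoxy-1H-indol-3-yl)-2-chloro-N,N-bis(4-methoxybenzyl)pyrimidin-4-amine
Product: 12 5-(7-bromo-4-methoxy-1H-indol-3-yl)-2-chloropyrimidin-4-amine
Conditions: CF3CO2H, 1,3-dimethoxybenzene (excess), 60 °C
Reagents that add atoms: none
Why: Acidolytic N-debenzylation: protonation releases the two 4-methoxybenzyl groups as stabilised benzyl cations (SN1), which 1,3-dimethoxybenzene intercepts by Friedel–Crafts alkylation so that the indole is not benzylated, while the chloropyrimidine, the aryl bromide and the methyl ether are inert to CF3CO2H.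

**Step 6**
Reactants: 12 5-(7-bromo-4-methoxy-1H-indol-3-yl)-2-chloropyrimidin-4-amine
Product: 13 2-bromo-5-(7-bromo-4-methoxy-1H-indol-3-yl)pyrimidin-4-amine
Conditions: Me3SiBr (excess), EtCN, 90 °C, sealed vessel; cold aq. NaHCO3
Reagents that add atoms: bromotrimethylsilane (Me3SiBr), C[Si](C)(C)Br
Why: Halogen exchange by SNAr (aromatic Finkelstein-type reaction of a 2-chloroazine): silylation or protonation of a ring nitrogen activates C2' towards bromide, and the exchange is driven by excess Me3SiBr and the stronger Si–Cl bond, whereas the aryl methyl ether and the C7–Br bond are untouched.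

**Step 7**
Reactants: 13 2-bromo-5-(7-bromo-4-methoxy-1H-indol-3-yl)pyrimidin-4-amine
Product: 14 3-(4-amino-2-bromopyrimidin-5-yl)-7-bromo-1H-indol-4-ol
Conditions: BBr3 (5 equiv), CH2Cl2, −78 °C to rt, Ar; cold aq. NaHCO3
Reagents that add atoms: none
Why: Lewis acid-mediated O-demethylation of an aryl methyl ether: BBr3 complexes the ether oxygen and bromide removes the methyl group by SN2, excess reagent covering the basic nitrogens, and aqueous work-up frees the phenol, so the oxidation-prone 4-hydroxyindole appears only in the last step.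

**Compound list**
1 | 1-(2,4-dichloropyrimidin-5-yl)ethan-1-one | CC(=O)c1cnc(Cl)nc1Cl | starting material
2 | bis(4-methoxybenzyl)amine | COc1ccc(CNCc2ccc(OC)cc2)cc1 | starting material
3 | 1-{4-[bis(4-methoxybenzyl)amino]-2-chloropyrimidin-5-yl}ethan-1-one | CC(=O)c1cnc(Cl)nc1N(Cc1ccc(OC)cc1)Cc1ccc(OC)cc1 | intermediate
4 | 2,4-dibromo-1-methoxybenzene | COc1ccc(Br)cc1Br | starting material
5 | (5-bromo-2-methoxyphenyl)magnesium chloride | COc1ccc(Br)cc1[Mg]Cl | intermediate
6 | 1-{4-[bis(4-methoxybenzyl)amino]-2-chloropyrimidin-5-yl}-1-(5-bromo-2-methoxyphenyl)ethan-1-ol (racemic) | COc1ccc(Br)cc1C(C)(O)c1cnc(Cl)nc1N(Cc1ccc(OC)cc1)Cc1ccc(OC)cc1 | intermediate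
7 | 5-[1-(5-bromo-2-methoxyphenyl)ethenyl]-2-chloro-N,N-bis(4-methoxybenzyl)pyrimidin-4-amine | C=C(c1cc(Br)ccc1OC)c1cnc(Cl)nc1N(Cc1ccc(OC)cc1)Cc1ccc(OC)cc1 | intermediate
8 | 5-[(E)-1-(5-bromo-2-methoxyphenyl)-2-nitroethenyl]-2-chloro-N,N-bis(4-methoxybenzyl)pyrimidin-4-amine | [O-][N+](=O)/C=C(/c1cc(Br)ccc1OC)c1cnc(Cl)nc1N(Cc1ccc(OC)cc1)Cc1ccc(OC)cc1 | intermediate
9 | 5-[(E)-1-(5-bromo-2-methoxyphenyl)-2-nitrosoethenyl]-2-chloro-N,N-bis(4-methoxybenzyl)pyrimidin-4-amine | O=N/C=C(/c1cc(Br)ccc1OC)c1cnc(Cl)nc1N(Cc1ccc(OC)cc1)Cc1ccc(OC)cc1 | intermediate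
10 | 5-[2-(5-bromo-2-methoxyphenyl)-2H-azirin-2-yl]-2-chloro-N,N-bis(4-methoxybenzyl)pyrimidin-4-amine (racemic) | COc1ccc(Br)cc1C2(C=N2)c3cnc(Cl)nc3N(Cc4ccc(OC)cc4)Cc5ccc(OC)cc5 | intermediate
11 | 5-(7-bromo-4-methoxy-1H-indol-3-yl)-2-chloro-N,N-bis(4-methoxybenzyl)pyrimidin-4-amine | COc1ccc(Br)c2[nH]cc(-c3cnc(Cl)nc3N(Cc3ccc(OC)cc3)Cc3ccc(OC)cc3)c12 | intermediate
12 | 5-(7-bromo-4-methoxy-1H-indol-3-yl)-2-chloropyrimidin-4-amine | COc1ccc(Br)c2[nH]cc(-c3cnc(Cl)nc3N)c12 | intermediate
13 | 2-bromo-5-(7-bromo-4-methoxy-1H-indol-3-yl)pyrimidin-4-amine | COc1ccc(Br)c2[nH]cc(-c3cnc(Br)nc3N)c12 | intermediate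
14 | 3-(4-amino-2-bromopyrimidin-5-yl)-7-bromo-1H-indol-4-ol | Nc1nc(Br)ncc1-c1c[nH]c2c(Br)ccc(O)c12 | target

**Step count.** Total: 7 steps. Longest linear sequence: 7 steps (1 → 3 → 7 → 8 → 11 → 12 → 13 → 14); arene 4 enters at step 2.

**Steps most likely to fail**

Step 4. The vinyl nitrene may undergo a 1,2-hydrogen shift to a ketenimine and end as a nitrile, or close onto pyrimidine C6' instead of the anisole ring; oxygen transfer may also be slow. Fallback (nitrogen loss from an azide in place of oxygen transfer), setting out from 7: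
- NBS in aqueous THF at 0 °C should give the bromohydrin 2-bromo-1-(5-bromo-2-methoxyphenyl)-1-{4-[bis(4-methoxybenzyl)amino]-2-chloropyrimidin-5-yl}ethan-1-ol F1.
- NaN3 in DMF/H2O at 50 °C would close it in the flask to the oxirane 5-[2-(5-bromo-2-methoxyphenyl)oxiran-2-yl]-2-chloro-N,N-bis(4-methoxybenzyl)pyrimidin-4-amine F2 and open this at its CH2 to the azido alcohol 2-azido-1-(5-bromo-2-methoxyphenyl)-1-{4-[bis(4-methoxybenzyl)amino]-2-chloropyrimidin-5-yl}ethan-1-ol F3.
- Dehydration with TsOH·H2O in PhMe at 50 °C, as in step 2, would give the vinyl azide 5-[(E)-2-azido-1-(5-bromo-2-methoxyphenyl)ethenyl]-2-chloro-N,N-bis(4-methoxybenzyl)pyrimidin-4-amine F4.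
- Heating F4 in PhMe at 100–110 °C (loss of N2 through azirine 10) should rejoin the route at 11.

Step 2. The basic Grignard reagent may enolise the hindered, amine-deactivated methyl ketone, or add to the pyrimidine ring. Fallback (cross-coupling in place of carbonyl addition), setting out from 3:
- KN(SiMe3)2 and PhNTf2 in THF at −78 °C would turn that same enolisation to advantage and give the enol triflate 1-{4-[bis(4-methoxybenzyl)amino]-2-chloropyrimidin-5-yl}ethenyl trifluoromethanesulfonate F5.
- Suzuki–Miyaura coupling with commercial (5-bromo-2-methoxyphenyl)boronic acid F6 (Pd(PPh3)4, aq. Na2CO3, dioxane, rt to 50 °C) would rejoin the route at 7. The vinyl triflate should add to zerovalent palladium before the aryl bromide or the chloropyrimidine does.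

Step 6. Chloride–bromide exchange on the amine-deactivated pyrimidine may stall and leave a mixed halide, or C2' may hydrolyse during work-up. Fallback (C–O activation in place of halide metathesis), setting out from 11:
- NaOAc in AcOH at 110 °C followed by aqueous work-up would give the pyrimidinone 4-[bis(4-methoxybenzyl)amino]-5-(7-bromo-4-methoxy-1H-indol-3-yl)pyrimidin-2(1H)-one F7.
- POBr3 in MeCN at 80 °C (deoxybromination) would give 2-bromo-5-(7-bromo-4-methoxy-1H-indol-3-yl)-N,N-bis(4-methoxybenzyl)pyrimidin-4-amine F8.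
- CF3CO2H with 1,3-dimethoxybenzene, as in step 5, would rejoin the route at 13.

**Further compounds**
F1 | step 4 | 2-bromo-1-(5-bromo-2-methoxyphenyl)-1-{4-[bis(4-methoxybenzyl)amino]-2-chloropyrimidin-5-yl}ethan-1-ol (racemic) | COc1ccc(Br)cc1C(O)(CBr)c1cnc(Cl)nc1N(Cc1ccc(OC)cc1)Cc1ccc(OC)cc1
F2 | step 4 | 5-[2-(5-bromo-2-methoxyphenyl)oxiran-2-yl]-2-chloro-N,N-bis(4-methoxybenzyl)pyrimidin-4-amine (racemic) | COc1ccc(Br)cc1C2(CO2)c3cnc(Cl)nc3N(Cc4ccc(OC)cc4)Cc5ccc(OC)cc5
F3 | step 4 | 2-azido-1-(5-bromo-2-methoxyphenyl)-1-{4-[bis(4-methoxybenzyl)amino]-2-chloropyrimidin-5-yl}ethan-1-ol (racemic) | COc1ccc(Br)cc1C(O)(CN=[N+]=[N-])c1cnc(Cl)nc1N(Cc1ccc(OC)cc1)Cc1ccc(OC)cc1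
F4 | step 4 | 5-[(E)-2-azido-1-(5-bromo-2-methoxyphenyl)ethenyl]-2-chloro-N,N-bis(4-methoxybenzyl)pyrimidin-4-amine | [N-]=[N+]=N/C=C(/c1cc(Br)ccc1OC)c1cnc(Cl)nc1N(Cc1ccc(OC)cc1)Cc1ccc(OC)cc1
F5 | step 2 | 1-{4-[bis(4-methoxybenzyl)amino]-2-chloropyrimidin-5-yl}ethenyl trifluoromethanesulfonate | C=C(OS(=O)(=O)C(F)(F)F)c1cnc(Cl)nc1N(Cc1ccc(OC)cc1)Cc1ccc(OC)cc1
F6 | step 2 | (5-bromo-2-methoxyphenyl)boronic acid | COc1ccc(Br)cc1B(O)O
F7 | step 6 | 4-[bis(4-methoxybenzyl)amino]-5-(7-bromo-4-methoxy-1H-indol-3-yl)pyrimidin-2(1H)-one | COc1ccc(Br)c2[nH]cc(-c3c[nH]c(=O)nc3N(Cc3ccc(OC)cc3)Cc3ccc(OC)cc3)c12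
F8 | step 6 | 2-bromo-5-(7-bromo-4-methoxy-1H-indol-3-yl)-N,N-bis(4-methoxybenzyl)pyrimidin-4-amine | COc1ccc(Br)c2[nH]cc(-c3cnc(Br)nc3N(Cc3ccc(OC)cc3)Cc3ccc(OC)cc3)c12
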